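Find when target stands highest in this flask, charged with 1.30 equivalents of coupling partner, and how high it stands there.

* time up to 15 d at which target stands highest
* the amount of target, in percent of the substrate charged, at that time

| flask | substrate | coupling partner | free catalyst | remark | time |
|---|---|---|---|---|---|
| Monday's | 0.30 M | 0.55 M | 7.5 mM | run made earlier |  |
| Friday's | 0.30 M | 0.86 M | 7.5 mM | run made earlier |  |
| flask | 0.30 M | 0.390 M | 7.5 mM |  | 15 d |

| run | time / d | target / % | substrate / % |
|---|---|---|---|
| Monday's | 0.500 | 53.8 | 22.5 |
| Monday's | 0.833 | 72.2 | 10.2 |
| Monday's | 1.25 | 81.5 | 4.1 |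
| Monday's | 2.00 | 84.2 | 1.1 |
| Monday's | 4.00 | 71.8 | 0.9 |
| Monday's | 6.00 | 57.8 | 0 |
| Monday's | 10.0 | 37.8 | 0.4 |
| Friday's | 0.500 | 62.8 | 19.7 |
| Friday's | 0.833 | 78.2 | 8.3 |
| Friday's | 1.25 | 84.6 | 3.2 |
| Friday's | 2.00 | 83.9 | 0.9 |
| Friday's | 4.00 | 70.2 | 0 |
| Friday's | 6.00 | 56.9 | 0.5 |
| Friday's | 10.0 | 37.2 | 0.3 |

(each reading ± 0.3 percentage points)



Watch the earlier runs in slow motion. In the first stage read substrate: at 0.500 d Monday's run holds 22.5% and Friday's 19.7%. What is neither substrate nor target then comes to 23.7% on Monday's run against 17.5% on Friday's, so read a pool of material that has left substrate and waits for coupling partner. In the middle, at 2.00 d, substrate stands at 1.1% on Monday's run and 0.9% on Friday's. At the end Monday's run reads 37.8% and Friday's 37.2% of target at 10.0 d, so between these two charges the late loss shows no clear dependence on partner.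

Now freeze what stays put. Take one coupling partner per target, with substrate as the limiting reagent, and keep 0.0900 M: the spare partner, the floor of c(coupling partner) once the substrate charge has been coupled in full. Monday's run has 0.250 M and Friday's 0.560 M, so this flask has a lower floor. Its coupling partner charge is still larger than its substrate charge. Its last waiting material should therefore meet partner, more slowly. Commit to a peak below Monday's 84.2% reading, later than that reading's 2.00 d, with 23.1% of the partner charge left at the end.

The forecast gives 82.5% at 2.3 d: “The peak comes when intermediate conversion equals target decay”.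

The flask gives 82.8% at 2.15 d.

    substrate + free catalyst → free catalyst + open intermediate (k = 20.0 /M/h)
    free catalyst + open intermediate ⇌ catalyst intermediate (K = 10.0 /M, k = 630 /M/h)
    coupling partner + catalyst intermediate → free catalyst + target (k = 15.0 /M/h)
    target → over-reaction product A (k = 2.50 × 10⁻⁵ /h)
    free catalyst + target → free catalyst + over-reaction product B (k = 0.580 /M/h)
    substrate ⇌ dormant form (K = 0.360, k = 0.0320 /h)

At 15.0 d this flask holds 23.1% of its coupling partner charge, and spare partner over that charge gives 23.1%. Subtract again for a neighbour charged with 0.23 M: it falls 0.0700 M short, which is 23.3% of the substrate charged. That neighbour ends with 0% of its partner, and its best is 65.1%. Its open intermediate and catalyst intermediate together hold 23.3% of the substrate charged at 15.0 d.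

(Readings and results are calculated on assumed constants; noise was put on by code.)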